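**Strategy**

Kuwanon C is disconnected at the C5–C6 bond of ring A. The oxygens on C5 and C7 of this phloroglucinol-type ring stand 1,3 to each other, so C5 can be read as an ester carbon and C7 as a ketone carbon. An intramolecular Claisen condensation on a fully substituted 4-pyranone, which already holds ring C, ring B and the C3 prenyl group, closes and aromatises ring A in one operation and fixes the second prenyl group at C8. The precursor is a 6-aryl-5-prenyl-4-pyranone with an ethyl ester on pyranone C3 and a 1-acetyl-4-methylpent-3-enyl chain on pyranone C2; it comes from an aroyl(prenyl)ketene, a β-enamino ester and a lateral acetylation.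

Key step: step 8

Remark: flavone numbering is used for the target and pyranone numbering for the monocyclic intermediates; the acetoacetate unit must carry its prenyl group on the γ-carbon (set by dianion alkylation), since only then can pyranone C3 aromatise and pyranone C2 keep a lateral CH2 for the acetylation; the ring B keto ester is made as its tert-butyl ester because that releases the acylketene at a moderate temperature; 7, 13, 16 and 17 are racemic and their stereocentres vanish on the way to the achiral target.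

**Route**

Step 1
Reactants: 1 methyl 2,4-dihydroxybenzoate; 2 chloromethyl methyl ether
Product: 3 methyl 2,4-bis(methoxymethoxy)benzoate
Conditions: NaH, DMF, 0 °C → rt
Reagents that add atoms: chloromethyl methyl ether (2), COCCl
Why: Williamson-type O-alkylation, in which NaH deprotonates both phenols, including the hydrogen-bonded 2-hydroxyl, and the phenoxides displace chloride from the reactive α-chloro ether.

Step 2
Reactants: 3 methyl 2,4-bis(methoxymethoxy)benzoate; 4 tert-butyl acetate
Product: 5 tert-butyl 3-[2,4-bis(methoxymethoxy)phenyl]-3-oxopropanoate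
Conditions: 4 (2.5 equiv), LiN(iPr)2, THF, −78 °C; then 3, −78 → 0 °C; aq. NH4Cl
Reagents that add atoms: tert-butyl acetate (4), CC(=O)OC(C)(C)C
Why: Crossed Claisen condensation, in which the non-enolisable benzoate can act only as acceptor and the excess lithium enolate drives the reaction by deprotonating the β-keto ester as it forms.

Step 3
Reactants: 5 tert-butyl 3-[2,4-bis(methoxymethoxy)phenyl]-3-oxopropanoate; 6 prenyl bromide (1-bromo-3-methylbut-2-ene)
Product: 7 tert-butyl 2-[2,4-bis(methoxymethoxy)benzoyl]-5-methylhex-4-enoate (racemic)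
Conditions: K2CO3, acetone, rt → 50 °C
Reagents that add atoms: prenyl bromide (6), CC(C)=CCBr
Why: C-alkylation of a β-keto ester enolate (acetoacetic ester alkylation) by SN2 attack on the primary allylic bromide, with the bulky ester and aroyl group disfavouring a second alkylation.

Step 4
Reactants: 8 ethyl acetoacetate; 6 prenyl bromide
Product: 9 ethyl 7-methyl-3-oxooct-6-enoate
Conditions: LiN(iPr)2 (2.2 equiv), THF, −78 → 0 °C; then 6, 0 °C; aq. NH4Cl
Reagents that add atoms: prenyl bromide (6), CC(C)=CCBr
Why: Weiler dianion alkylation, in which the second deprotonation creates the more reactive γ-carbanion and only this carbon is alkylated by the allylic bromide.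

Step 5
Reactants: 9 ethyl 7-methyl-3-oxooct-6-enoate; 10 pyrrolidine
Product: 11 ethyl (2E)-7-methyl-3-(pyrrolidin-1-yl)octa-2,6-dienoate
Conditions: pyrrolidine (1.2 equiv), cat. AcOH, toluene, reflux (Dean–Stark)
Reagents that add atoms: pyrrolidine (10), C1CCNC1
Why: Enamine condensation of a secondary amine with the ketone of a β-keto ester gives the conjugated β-enamino ester, driven by azeotropic removal of water; the E isomer is expected and the geometry is of no consequence later.

Step 6
Reactants: 7 tert-butyl 2-[2,4-bis(methoxymethoxy)benzoyl]-5-methylhex-4-enoate; 11 ethyl (2E)-7-methyl-3-(pyrrolidin-1-yl)octa-2,6-dienoate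
Product: 14 ethyl 6-[2,4-bis(methoxymethoxy)phenyl]-5-(3-methylbut-2-en-1-yl)-2-(4-methylpent-3-en-1-yl)-4-oxo-4H-pyran-3-carboxylate, via aroyl(prenyl)ketene 12 (not isolated), via C-acylated enamino ester 13 (not isolated)
Conditions: 11 (1.5 equiv), xylene, 140 °C, N2 sweep, slow addition of 7; then AcOH, 60 °C
Reagents that add atoms: none
Why: Thermal loss of tert-butanol from the α-monosubstituted tert-butyl β-keto ester should give the acylketene, which is C-acylated by the nucleophilic β-carbon of the enamino ester (formal [4+2] of an acylketene with an enamine, Stork-type acylation), and acid then lets the aroyl enol oxygen displace pyrrolidine to give the 4-pyranone with a regiochemistry fixed by the polarity of both partners.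

Step 7
Reactants: 14 ethyl 6-[2,4-bis(methoxymethoxy)phenyl]-5-(3-methylbut-2-en-1-yl)-2-(4-methylpent-3-en-1-yl)-4-oxo-4H-pyran-3-carboxylate; 15 N-methoxy-N-methylacetamide
Product: 16 ethyl 6-[2,4-bis(methoxymethoxy)phenyl]-5-(3-methylbut-2-en-1-yl)-2-(6-methyl-2-oxohept-5-en-3-yl)-4-oxo-4H-pyran-3-carboxylate (racemic)
Conditions: LiN(iPr)2 (1.1 equiv), THF, −78 °C; then 15 (1.5 equiv), −78 → 0 °C; aq. NH4Cl
Reagents that add atoms: N-methoxy-N-methylacetamide (15), CC(=O)N(C)OC
Why: Lateral (vinylogous) metalation removes a proton from the methylene on pyranone C2, the only site that is γ to both the ring carbonyl and the ester, and the dienolate is acylated at its exocyclic carbon by the Weinreb amide, whose chelated tetrahedral adduct prevents over-addition until work-up.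

Step 8
Reactants: 16 ethyl 6-[2,4-bis(methoxymethoxy)phenyl]-5-(3-methylbut-2-en-1-yl)-2-(6-methyl-2-oxohept-5-en-3-yl)-4-oxo-4H-pyran-3-carboxylate
Product: 18 2-[2,4-bis(methoxymethoxy)phenyl]-5,7-dihydroxy-3,8-bis(3-methylbut-2-en-1-yl)-4H-chromen-4-one, via ring A cyclohexanedione tautomer 17 (not isolated)
Conditions: LiN(iPr)2 (3.5 equiv), THF, −78 → 0 °C; aq. NH4Cl
Reagents that add atoms: none
Why: Proposed new method: LiN(iPr)2 should first remove the acidic C8 proton (α to the ketone and vinylogous to the pyranone carbonyl and the ester) and then a methyl proton, giving a 1,3-dianion whose terminal CH2 carbanion adds to the neighbouring ester carbonyl; loss of ethoxide gives dione 17, which enolises at once to the aromatic 5,7-dihydroxy ring A. The closest known reactions are the base-mediated Claisen cyclisation of 2-(2-oxopropyl)benzoates to naphthalene-1,3-diols and the acylation of β-diketone dianions by esters. Ring A closes in a 6-(enolendo)-exo-trig mode, which is geometrically easy because the ester and the keto side chain sit on adjacent carbons of the planar pyranone. No stereocentre is formed, and the racemic centre at C8 becomes an aromatic carbon. The step needs C- over O-acylation: the dianion carries its highest charge density on the terminal carbon, an enol lactone from oxygen attack can be reopened by ethoxide, and aromatisation makes the carbon pathway irreversible. The C8 prenyl group cannot end up elsewhere because it sits on the carbon that links the ketone to C8a.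

Step 9
Reactants: 18 2-[2,4-bis(methoxymethoxy)phenyl]-5,7-dihydroxy-3,8-bis(3-methylbut-2-en-1-yl)-4H-chromen-4-one
Product: 19 Kuwanon C, 2-(2,4-dihydroxyphenyl)-5,7-dihydroxy-3,8-bis(3-methylbut-2-en-1-yl)-4H-chromen-4-one
Conditions: 3 M HCl (aq.), MeOH, 40 °C, stopped at full conversion
Reagents that add atoms: none
Why: Acid-catalysed acetal exchange with methanol (methoxymethyl ether cleavage) is much faster than protonation of the trisubstituted prenyl alkenes by dilute acid, so both prenyl groups and the free phenols should survive.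

**Compound list**

1 | methyl 2,4-dihydroxybenzoate | COC(=O)c1ccc(O)cc1O | starting material
2 | chloromethyl methyl ether | COCCl | starting material
3 | methyl 2,4-bis(methoxymethoxy)benzoate | COC(=O)c1ccc(OCOC)cc1OCOC | intermediate
4 | tert-butyl acetate | CC(=O)OC(C)(C)C | starting material
5 | tert-butyl 3-[2,4-bis(methoxymethoxy)phenyl]-3-oxopropanoate | CC(C)(C)OC(=O)CC(=O)c1ccc(OCOC)cc1OCOC | intermediate
6 | prenyl bromide (1-bromo-3-methylbut-2-ene) | CC(C)=CCBr | starting material
7 | tert-butyl 2-[2,4-bis(methoxymethoxy)benzoyl]-5-methylhex-4-enoate (racemic) | CC(C)=CCC(C(=O)OC(C)(C)C)C(=O)c1ccc(OCOC)cc1OCOC | intermediate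
8 | ethyl acetoacetate | CCOC(=O)CC(C)=O | starting material
9 | ethyl 7-methyl-3-oxooct-6-enoate | CCOC(=O)CC(=O)CCC=C(C)C | intermediate
10 | pyrrolidine | C1CCNC1 | starting material
11 | ethyl (2E)-7-methyl-3-(pyrrolidin-1-yl)octa-2,6-dienoate | CCOC(=O)/C=C(\CCC=C(C)C)N1CCCC1 | intermediate
12 | 2-[2,4-bis(methoxymethoxy)benzoyl]-5-methylhexa-1,4-dien-1-one (aroyl(prenyl)ketene, not isolated) | CC(C)=CCC(=C=O)C(=O)c1ccc(OCOC)cc1OCOC | intermediate
13 | ethyl 2-{2-[2,4-bis(methoxymethoxy)benzoyl]-5-methylhex-4-enoyl}-7-methyl-3-(pyrrolidin-1-yl)octa-2,6-dienoate (racemic, not isolated) | CCOC(=O)C(C(=O)C(CC=C(C)C)C(=O)c1ccc(OCOC)cc1OCOC)=C(CCC=C(C)C)N1CCCC1 | intermediate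
14 | ethyl 6-[2,4-bis(methoxymethoxy)phenyl]-5-(3-methylbut-2-en-1-yl)-2-(4-methylpent-3-en-1-yl)-4-oxo-4H-pyran-3-carboxylate | CCOC(=O)c1c(CCC=C(C)C)oc(-c2ccc(OCOC)cc2OCOC)c(CC=C(C)C)c1=O | intermediate
15 | N-methoxy-N-methylacetamide | CC(=O)N(C)OC | starting material
16 | ethyl 6-[2,4-bis(methoxymethoxy)phenyl]-5-(3-methylbut-2-en-1-yl)-2-(6-methyl-2-oxohept-5-en-3-yl)-4-oxo-4H-pyran-3-carboxylate (racemic) | CCOC(=O)c1c(C(CC=C(C)C)C(C)=O)oc(-c2ccc(OCOC)cc2OCOC)c(CC=C(C)C)c1=O | intermediate
17 | 2-[2,4-bis(methoxymethoxy)phenyl]-3,8-bis(3-methylbut-2-en-1-yl)-6,8-dihydro-4H-chromene-4,5,7-trione (racemic, not isolated) | CC(C)=CCC1C(=O)CC(=O)c2c1oc(-c1ccc(OCOC)cc1OCOC)c(CC=C(C)C)c2=O | intermediate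
18 | 2-[2,4-bis(methoxymethoxy)phenyl]-5,7-dihydroxy-3,8-bis(3-methylbut-2-en-1-yl)-4H-chromen-4-one | CC(C)=CCc1c(-c2ccc(OCOC)cc2OCOC)oc2c(CC=C(C)C)c(O)cc(O)c2c1=O | intermediate
19 | Kuwanon C | CC(C)=CCc1c(-c2ccc(O)cc2O)oc2c(CC=C(C)C)c(O)cc(O)c2c1=O | target

**Step count and risk**

Total step count: 9. Longest linear sequence: 7 steps (steps 1, 2, 3, 6, 7, 8, 9).

Steps most likely to fail:

1. Step 8 (the proposed new method). The second deprotonation may stay incomplete, so that the monoanion is recovered or closes through oxygen to an enol lactone; amide base may also add to the electron-poor pyranone and open it. Fallback by known chemistry (classical diketone route to the flavone), setting out from 3 and coming back at 19: commercial 1-(2,4,6-trihydroxyphenyl)ethanone would be C-prenylated once with 6 (aq. KOH, 0 °C) to 1-[2,4,6-trihydroxy-3-(3-methylbut-2-en-1-yl)phenyl]ethanone F1. Chloromethyl methyl ether 2 with K2CO3 in acetone should protect the 4-hydroxyl and the less hindered of the two chelated hydroxyls and leave the one next to the prenyl group free, giving 1-[2-hydroxy-4,6-bis(methoxymethoxy)-3-(3-methylbut-2-en-1-yl)phenyl]ethanone F2. Crossed Claisen condensation of the dianion of F2 (LiN(SiMe3)2, THF) with ester 3 would give 1-[2,4-bis(methoxymethoxy)phenyl]-3-[2-hydroxy-4,6-bis(methoxymethoxy)-3-(3-methylbut-2-en-1-yl)phenyl]propane-1,3-dione F3. Its central carbon would be alkylated with 6 (K2CO3, acetone) to racemic 1-[2,4-bis(methoxymethoxy)phenyl]-3-[2-hydroxy-4,6-bis(methoxymethoxy)-3-(3-methylbut-2-en-1-yl)phenyl]-2-(3-methylbut-2-en-1-yl)propane-1,3-dione F4. Cyclodehydration (NaOAc, AcOH, 90 °C) would give 2-[2,4-bis(methoxymethoxy)phenyl]-5,7-bis(methoxymethoxy)-3,8-bis(3-methylbut-2-en-1-yl)-4H-chromen-4-one F5, and the conditions of step 9 would then lead to 19.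

2. Step 6. Ketene release from the α-substituted ester may be slow, and the ketene may dimerise, be captured by pyrrolidine set free too early, or be attacked by the ortho methoxymethoxy oxygen with transfer of the acetal group. Fallback without a ketene (triketone route), setting out from 9 and 3 and coming back at 14: commercial 5-methylhex-4-enoic acid would be converted with oxalyl chloride into 5-methylhex-4-enoyl chloride F6. C-acylation of 9 with F6 (MgCl2, pyridine, CH2Cl2) would give ethyl 7-methyl-2-(5-methylhex-4-enoyl)-3-oxooct-6-enoate F7, in which both acyl arms are identical. Its dianion (LiN(iPr)2, 3 equiv, THF) would be aroylated at a terminal α-methylene by ester 3 to give racemic ethyl 2-{2-[2,4-bis(methoxymethoxy)benzoyl]-5-methylhex-4-enoyl}-7-methyl-3-oxooct-6-enoate F8. Neutral cyclodehydration of the 1,3,5-triketone unit (PPh3, CCl4, THF, rt) would close the pyranone 14.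

3. Step 7. Acylation of the hindered, ester-stabilised secondary lateral anion by the Weinreb amide may be sluggish, so that starting material returns or acylation occurs on oxygen. Fallback that forms the two bonds at the lateral carbon in the opposite order, setting out from 7 and 8 and coming back at 16: 8 and 10 would be condensed as in step 5 to ethyl (2E)-3-(pyrrolidin-1-yl)but-2-enoate F9. Union with 7 under the conditions of step 6 would give ethyl 6-[2,4-bis(methoxymethoxy)phenyl]-2-methyl-5-(3-methylbut-2-en-1-yl)-4-oxo-4H-pyran-3-carboxylate F10. Its unhindered primary lateral anion (LiN(iPr)2, THF, −78 °C) would be acetylated with 15 to ethyl 6-[2,4-bis(methoxymethoxy)phenyl]-5-(3-methylbut-2-en-1-yl)-4-oxo-2-(2-oxopropyl)-4H-pyran-3-carboxylate F11. The doubly activated methylene of F11 would then be C-prenylated with 6 (K2CO3, acetone, rt) to give 16.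

**Further compounds**

F1 | step 8 | 1-[2,4,6-trihydroxy-3-(3-methylbut-2-en-1-yl)phenyl]ethanone | CC(=O)c1c(O)cc(O)c(CC=C(C)C)c1O
F2 | step 8 | 1-[2-hydroxy-4,6-bis(methoxymethoxy)-3-(3-methylbut-2-en-1-yl)phenyl]ethanone | CC(=O)c1c(OCOC)cc(OCOC)c(CC=C(C)C)c1O
F3 | step 8 | 1-[2,4-bis(methoxymethoxy)phenyl]-3-[2-hydroxy-4,6-bis(methoxymethoxy)-3-(3-methylbut-2-en-1-yl)phenyl]propane-1,3-dione | COCOc1ccc(C(=O)CC(=O)c2c(OCOC)cc(OCOC)c(CC=C(C)C)c2O)c(OCOC)c1
F4 | step 8 | 1-[2,4-bis(methoxymethoxy)phenyl]-3-[2-hydroxy-4,6-bis(methoxymethoxy)-3-(3-methylbut-2-en-1-yl)phenyl]-2-(3-methylbut-2-en-1-yl)propane-1,3-dione (racemic) | COCOc1ccc(C(=O)C(CC=C(C)C)C(=O)c2c(OCOC)cc(OCOC)c(CC=C(C)C)c2O)c(OCOC)c1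
F5 | step 8 | 2-[2,4-bis(methoxymethoxy)phenyl]-5,7-bis(methoxymethoxy)-3,8-bis(3-methylbut-2-en-1-yl)-4H-chromen-4-one | CC(C)=CCc1c(-c2ccc(OCOC)cc2OCOC)oc2c(CC=C(C)C)c(OCOC)cc(OCOC)c2c1=O
F6 | step 6 | 5-methylhex-4-enoyl chloride | CC(C)=CCCC(=O)Cl
F7 | step 6 | ethyl 7-methyl-2-(5-methylhex-4-enoyl)-3-oxooct-6-enoate | CCOC(=O)C(C(=O)CCC=C(C)C)C(=O)CCC=C(C)C
F8 | step 6 | ethyl 2-{2-[2,4-bis(methoxymethoxy)benzoyl]-5-methylhex-4-enoyl}-7-methyl-3-oxooct-6-enoate (racemic) | CCOC(=O)C(C(=O)CCC=C(C)C)C(=O)C(CC=C(C)C)C(=O)c1ccc(OCOC)cc1OCOC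
F9 | step 7 | ethyl (2E)-3-(pyrrolidin-1-yl)but-2-enoate | CCOC(=O)/C=C(\C)N1CCCC1
F10 | step 7 | ethyl 6-[2,4-bis(methoxymethoxy)phenyl]-2-methyl-5-(3-methylbut-2-en-1-yl)-4-oxo-4H-pyran-3-carboxylate | CCOC(=O)c1c(C)oc(-c2ccc(OCOC)cc2OCOC)c(CC=C(C)C)c1=O
F11 | step 7 | ethyl 6-[2,4-bis(methoxymethoxy)phenyl]-5-(3-methylbut-2-en-1-yl)-4-oxo-2-(2-oxopropyl)-4H-pyran-3-carboxylate | CCOC(=O)c1c(CC(C)=O)oc(-c2ccc(OCOC)cc2OCOC)c(CC=C(C)C)c1=O
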